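**Retrosynthetic overview**
1. Last step: a base-triggered Michael/Claisen cascade on an aldol adduct. C8 adds to C16 (cyclopentane), then C2 attacks C3 with opening of a γ-lactone (cyclooctane, enolised β-keto lactone).
2. The aldol adduct comes from a proline aldol (C8–C9) between a cage aldehyde and a C3–C8 keto lactone; the keto lactone comes from methacrolein and butane-2,3-dione by NHC homoenolate annulation.
3. The cage aldehyde (2-oxabicyclo[2.2.2]octane fused to a spiro tetronate) comes from hydroxyl-directed epoxidation of a 1,2-dimethylcyclohexenol and anti opening at C12 by the tetronic acid oxygen.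
4. The spiro tetronic acid comes from acetate aldol/oxidation on a cyclohexene carrying C15(OAc)(CHO); C11–OH and the C12 methyl come from Rubottom oxidation, enol triflate formation and Stille methylation.
5. The cyclohexene comes from an ammonium-salt-catalysed enantioselective Diels–Alder of 2-acetoxyacrolein with a 2-silyloxy diene. Ring order: cyclohexene, tetronate, oxabicyclooctane, cyclopentane, cyclooctane.

Atom labels used below (target): C1 lactone C=O, C2, C3 enol carbon, C4 CHMe, C5 CH2, C6 C(OH)Me, C7 ketone, C8, C9 CHOH, C10, C11 CHOH, C12 C(Me)–O, C13 C(OH)Me, C14 CH2, C15 spiro C–O(lactone), C16 ether carbon bonded to C2, C8 and C15.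

Assumption: the SMILES is taken as the full definition of the target (enol tautomer as drawn), and each chiral catalyst is used as the enantiomer that gives the configuration shown (assigned by analogy with its accepted model; the antipode is used if induction is opposite).

**Step 1**
Reactants: 1 2,2-dimethyl-1,3-dioxan-5-one
Product: 2 dioxin enol acetate
Conditions: KN(SiMe3)2, THF, −78 °C; then Ac2O, −78 → 0 °C
Reagents that add atoms: acetic anhydride, CC(=O)OC(C)=O
Why: O-acylation of the potassium enolate of the dioxanone (enol ester formation) gives the 4H-1,3-dioxin enol acetate.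

**Step 2**
Reactants: 2 dioxin enol acetate
Product: 3 2-acetoxyacrolein
Conditions: toluene, 130 °C (sealed tube), then distil
Reagents that add atoms: none
Why: thermal retro-hetero-Diels–Alder cycloreversion of the 4H-1,3-dioxin expels acetone and unmasks the α-acyloxy enal.

**Step 3**
Reactants: 4 2,2-dimethoxyacetaldehyde; 5 dimethyl (2-oxobutyl)phosphonate
Product: 6 (E)-6,6-dimethoxyhex-4-en-3-one
Conditions: K2CO3, H2O/THF, 0 °C → rt
Reagents that add atoms: none
Why: Horner–Wadsworth–Emmons olefination with a stabilised β-keto phosphonate gives the E-enone.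

**Step 4**
Reactants: 6 (E)-6,6-dimethoxyhex-4-en-3-one
Product: 7 silyloxy diene
Conditions: KN(SiMe3)2, THF, −78 °C; then TBSCl, −78 → 0 °C
Reagents that add atoms: tert-butyldimethylsilyl chloride, CC(C)(C)[Si](C)(C)Cl
Why: kinetic α'-deprotonation of the ethyl ketone gives the Z-enolate, and O-silylation (silyl enol ether formation) gives the 2-silyloxy diene with the terminal methyl on the outside.

**Step 5**
Reactants: 7 silyloxy diene; 3 2-acetoxyacrolein
Product: 8 Diels–Alder adduct
Conditions: (S)-1,1'-binaphthyl-2,2'-diamine (10 mol%), (CF3SO2)2NH (19 mol%), EtCN, −40 °C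
Reagents that add atoms: none
Why: Diels–Alder reaction under iminium activation by a chiral primary ammonium salt (a catalyst class established for α-acyloxyacroleins), in which the nucleophilic C13 of the silyl dienol ether bonds to the enal β-carbon C14 and C10 to C15 (para to OTBS), the endo-iminium transition state places CHO, CH(OMe)2 and the C13 methyl cis, and the catalyst shields one enal face so that C15 (and with it C10 and C13) is set.

**Step 6**
Reactants: 8 Diels–Alder adduct
Product: 10 α-silyloxy ketone, via silyloxy epoxide 9 (not isolated)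
Conditions: dimethyldioxirane, acetone/CH2Cl2, −78 → 0 °C; then pyridinium p-toluenesulfonate (cat.), rt
Reagents that add atoms: dimethyldioxirane, CC1(C)OO1
Why: Rubottom oxidation, in which the silyl enol ether is epoxidised anti to the cis C10 and C13 substituents and a 1,4-silyl shift then leaves OTBS at C11 on the acetate face (sets C11).

**Step 7**
Reactants: 10 α-silyloxy ketone
Product: 11 enol triflate
Conditions: KN(SiMe3)2, THF, −78 °C; then PhN(SO2CF3)2
Reagents that add atoms: N-phenylbis(trifluoromethanesulfonimide), O=S(=O)(N(c1ccccc1)S(=O)(=O)C(F)(F)F)C(F)(F)F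
Why: enol triflate formation, with enolisation directed away from the α-silyloxy carbon so that the double bond is fixed at C12=C13; the aldehyde has no α-hydrogen and the acetate is less acidic than the ketone.

**Step 8**
Reactants: 11 enol triflate
Product: 12 dimethylcyclohexene aldehyde
Conditions: SnMe4, Pd(PPh3)4 (5 mol%), LiCl, DMF, 80 °C
Reagents that add atoms: tetramethylstannane, C[Sn](C)(C)C
Why: Stille cross-coupling (oxidative addition of zerovalent palladium into the vinyl triflate, then methyl transfer from tin) installs the C12 methyl under neutral conditions that spare aldehyde, acetate and acetal.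

**Step 9**
Reactants: 12 dimethylcyclohexene aldehyde
Product: 13 hydroxy spirolactone
Conditions: LiN(iPr)2 (1.1 equiv), THF, −78 °C; AcOH quench
Reagents that add atoms: none
Why: intramolecular acetate aldol addition onto the neighbouring non-enolisable aldehyde closes the γ-lactone (C2–C16 bond); the new carbinol centre C16 forms as a mixture that is removed in the next step.

**Step 10**
Reactants: 13 hydroxy spirolactone
Product: 14 silyl-protected spirotetronic acid
Conditions: nPr4N[RuO4] (5 mol%), N-methylmorpholine N-oxide, 4 Å MS, CH2Cl2, rt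
Reagents that add atoms: none
Why: Ley–Griffith oxidation of the β-hydroxy lactone gives the β-keto lactone, which rests as the tetronic acid enol.

**Step 11**
Reactants: 14 silyl-protected spirotetronic acid
Product: 15 spirotetronic acid allylic alcohol
Conditions: HF·pyridine, THF/pyridine, 0 °C → rt
Reagents that add atoms: none
Why: fluoride-mediated silyl ether cleavage frees the C11 allylic hydroxyl needed to direct the epoxidation.

**Step 12**
Reactants: 15 spirotetronic acid allylic alcohol
Product: 18 cage aldehyde, via epoxy alcohol 16 (not isolated), via cage acetal 17 (not isolated)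
Conditions: VO(acac)2 (5 mol%), t-BuOOH, CH2Cl2, 0 °C → rt; then TsOH·H2O, acetone/H2O, rt
Reagents that add atoms: tert-butyl hydroperoxide, CC(C)(C)OO; water, O
Why: hydroxyl-directed vanadium-catalysed epoxidation puts the oxygen on the C12=C13 face cis to C11–OH, and the tetronic acid oxygen, held over the ring in the plane through C15 and C12, then opens the epoxide at C12 with inversion (acid-promoted anti epoxide opening, the mode used for the abyssomicin core), which sets C12 and C13 before aqueous acid hydrolyses the acetal.

**Step 13**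
Reactants: 19 methacrolein; 20 butane-2,3-dione
Product: 21 keto lactone
Conditions: (5aS,10bR)-2-(2,4,6-trimethylphenyl)-5a,10b-dihydro-4H,6H-indeno[2,1-b][1,2,4]triazolo[4,3-d][1,4]oxazin-2-ium chloride (10 mol%), 1,8-diazabicyclo[5.4.0]undec-7-ene (15 mol%), LiCl (20 mol%), THF, rt, slow addition of 19
Reagents that add atoms: none
Why: NHC homoenolate [3+2] annulation of an enal with an activated ketone, in which the β-carbon of the Breslow homoenolate adds to one face of a diketone carbonyl (sets C6), catalyst-controlled α-protonation of the azolium enol sets C4, and lactonisation releases the carbene.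

**Step 14**
Reactants: 18 cage aldehyde; 21 keto lactone
Product: 22 aldol adduct
Conditions: (S)-proline (30 mol%), DMSO, rt, equimolar partners at high concentration
Reagents that add atoms: none
Why: proline-catalysed direct aldol addition (enamine catalysis), in which only the methyl side of the ketone of 21 can form an enamine, the hindered α-branched aldehyde cannot self-condense, and (S)-proline directs attack to the aldehyde re face to give the (9R)-carbinol.

**Step 15**
Reactants: 22 aldol adduct
Product: 24 target CNP0073514.1, via Michael adduct 23 (not isolated)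
Conditions: LiN(SiMe3)2 (5 equiv), THF, −78 → 0 °C; AcOH quench
Reagents that add atoms: none
Why: Proposed new method: excess amide base turns 22 into its alkoxide/C8-enolate form (an enolised aldolate cannot cleave by retro-aldol), C8 adds 5-exo to the tetronate carbon C16 from the only face the C9–C10 tether allows (sets C16 and, reversibly, C8), and the C2 lactone enolate so formed attacks the γ-lactone carbonyl C3 in an unstrained seven-membered mode, which frees the C6 alkoxide, closes the eight-membered ring and becomes irreversible on deprotonation of the β-keto lactone, whereas direct attack of C8 on C3 would need a strained 7-oxanorbornane-type transition state; the closest known reaction types are the Michael–Dieckmann annulation and the transannular enolate Michael addition onto C16 that turns abyssomicin C into abyssomicin D.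

**Compound list**
1 | 2,2-dimethyl-1,3-dioxan-5-one | CC1(C)OCC(=O)CO1 | starting material
2 | dioxin enol acetate: 2,2-dimethyl-4H-1,3-dioxin-5-yl acetate | CC(=O)OC1=COC(C)(C)OC1 | intermediate
3 | 2-acetoxyacrolein (3-oxoprop-1-en-2-yl acetate) | CC(=O)OC(=C)C=O | intermediate
4 | 2,2-dimethoxyacetaldehyde | COC(OC)C=O | starting material
5 | dimethyl (2-oxobutyl)phosphonate | CCC(=O)CP(=O)(OC)OC | starting material
6 | (E)-6,6-dimethoxyhex-4-en-3-one | CCC(=O)/C=C/C(OC)OC | intermediate
7 | silyloxy diene: tert-butyl{[(2Z,4E)-6,6-dimethoxyhexa-2,4-dien-3-yl]oxy}dimethylsilane | C/C=C(\O[Si](C)(C)C(C)(C)C)/C=C/C(OC)OC | intermediate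
8 | Diels–Alder adduct: [(1S,2S,5S)-4-(tert-butyldimethylsilyloxy)-2-(dimethoxymethyl)-1-formyl-5-methylcyclohex-3-en-1-yl] acetate; CHO, CH(OMe)2 and 5-Me mutually cis | CC(=O)O[C@@]1(C=O)C[C@H](C)C(O[Si](C)(C)C(C)(C)C)=C[C@@H]1C(OC)OC | intermediate
9 | silyloxy epoxide: 3,4-epoxide of 8 on the ring face that carries the acetoxy group | CC(=O)O[C@@]1(C=O)C[C@H](C)[C@@]2(O[Si](C)(C)C(C)(C)C)O[C@H]2[C@@H]1C(OC)OC | intermediate
10 | α-silyloxy ketone: [(1S,2S,3S,5S)-3-(tert-butyldimethylsilyloxy)-2-(dimethoxymethyl)-1-formyl-5-methyl-4-oxocyclohexyl] acetate; 3-OTBS cis to 1-OAc | CC(=O)O[C@@]1(C=O)C[C@H](C)C(=O)[C@@H](O[Si](C)(C)C(C)(C)C)[C@@H]1C(OC)OC | intermediate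
11 | enol triflate: [(1S,2S,3S)-3-(tert-butyldimethylsilyloxy)-2-(dimethoxymethyl)-1-formyl-5-methyl-4-(trifluoromethylsulfonyloxy)cyclohex-4-en-1-yl] acetate | CC(=O)O[C@@]1(C=O)CC(C)=C(OS(=O)(=O)C(F)(F)F)[C@@H](O[Si](C)(C)C(C)(C)C)[C@@H]1C(OC)OC | intermediate
12 | dimethylcyclohexene aldehyde: [(1S,2S,3S)-3-(tert-butyldimethylsilyloxy)-2-(dimethoxymethyl)-1-formyl-4,5-dimethylcyclohex-4-en-1-yl] acetate | CC(=O)O[C@@]1(C=O)CC(C)=C(C)[C@@H](O[Si](C)(C)C(C)(C)C)[C@@H]1C(OC)OC | intermediate
13 | hydroxy spirolactone: 7-(tert-butyldimethylsilyloxy)-6-(dimethoxymethyl)-4-hydroxy-8,9-dimethyl-1-oxaspiro[4.5]dec-8-en-2-one; ring configuration as in 12, C4 epimers | O=C1CC(O)[C@]2(O1)CC(C)=C(C)[C@@H](O[Si](C)(C)C(C)(C)C)[C@@H]2C(OC)OC | intermediate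
14 | silyl-protected spirotetronic acid: 7-(tert-butyldimethylsilyloxy)-6-(dimethoxymethyl)-4-hydroxy-8,9-dimethyl-1-oxaspiro[4.5]deca-3,8-dien-2-one; ring configuration as in 12 | O=C1C=C(O)[C@]2(O1)CC(C)=C(C)[C@@H](O[Si](C)(C)C(C)(C)C)[C@@H]2C(OC)OC | intermediate
15 | spirotetronic acid allylic alcohol: 6-(dimethoxymethyl)-4,7-dihydroxy-8,9-dimethyl-1-oxaspiro[4.5]deca-3,8-dien-2-one; 7-OH trans to 6-CH(OMe)2 and on the face of the lactone ring oxygen | O=C1C=C(O)[C@]2(O1)CC(C)=C(C)[C@@H](O)[C@@H]2C(OC)OC | intermediate
16 | epoxy alcohol: 8,9-epoxide of 15 cis to the 7-OH | O=C1C=C(O)[C@]2(O1)C[C@@]3(C)O[C@@]3(C)[C@@H](O)[C@@H]2C(OC)OC | intermediate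
17 | cage acetal: 2-oxabicyclo[2.2.2]octane (C12–O–C16 ether) fused to the butenolide C16=C2–C1(=O)–O–C15, with C10–CH(OMe)2, C11–OH, C12–Me and C13(OH)Me; both hydroxyls anti to the ether bridge | O=C1C=C2O[C@]3(C)[C@@H](O)[C@H](C(OC)OC)[C@@]2(O1)C[C@@]3(C)O | intermediate
18 | cage aldehyde: as 17 with C10–CHO | O=C1C=C2O[C@]3(C)[C@@H](O)[C@H](C=O)[C@@]2(O1)C[C@@]3(C)O | intermediate
19 | methacrolein (2-methylprop-2-enal) | CC(=C)C=O | starting material
20 | butane-2,3-dione | CC(=O)C(C)=O | starting material
21 | keto lactone: (3S,5S)-5-acetyl-3,5-dimethyloxolan-2-one; 3-Me cis to acetyl | C[C@H]1C[C@](C)(OC1=O)C(C)=O | intermediate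
22 | aldol adduct: cage of 18 with C9 as (9R)-CH(OH) linked through C8H2 to the ketone carbonyl C7 of the lactone unit of 21 | C[C@H]1C[C@](C)(OC1=O)C(=O)C[C@@H](O)[C@H]2[C@H](O)[C@@]3(C)OC4=CC(=O)O[C@@]24C[C@@]3(C)O | intermediate
23 | Michael adduct: 22 after C8–C16 bond formation (cyclopentane closed, saturated lactone with C2H2, γ-lactone unit intact) | C[C@H]1C[C@](C)(OC1=O)C(=O)[C@@H]2[C@@H](O)[C@H]3[C@H](O)[C@@]4(C)O[C@@]25CC(=O)O[C@@]35C[C@@]4(C)O | intermediate
24 | target CNP0073514.1 | C[C@H]1C[C@](C)(O)C(=O)[C@@H]2[C@@H](O)[C@H]3[C@H](O)[C@@]4(C)O[C@@]25/C(=C\1O)C(=O)O[C@@]35C[C@@]4(C)O | target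

**Step count**
Total: 15 steps. Longest linear sequence: 12 steps (steps 3–12, 14, 15, from 4 and 5).

**Three steps most likely to fail**

Step 15 (the proposed new cascade). The risks are a slow Michael addition to the singly activated tetronate, epimerisation at C4 through the γ-lactone enolate, and loss of the aldolate. The fallback uses known reactions and runs from 22 to 24 with the two ring closures separated and the nucleophile changed from an enolate to a silyl enol ether. Silylation of 22 (Me3SiOSO2CF3, Et3N, CH2Cl2) gives the tris-O-silyl silyl enol ether F4. A Lewis-acid Mukaiyama–Michael addition (SnCl4, CH2Cl2, −78 °C, aqueous work-up) closes the cyclopentane and gives the silylated Michael adduct F5. A separate Claisen condensation of its lactone enolate onto the γ-lactone (LiN(SiMe3)2, THF, −78 → 0 °C) closes the eight-membered ring and gives the silylated target F6. HF·pyridine then returns to the route at 24.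

Step 5 (Diels–Alder). The silyl dienol ether and the dimethyl acetal may not survive the protic ammonium salt and the water released on iminium formation, and the endo/exo ratio is not assured. The fallback sets out from 7 and 3 and comes back at 8. It replaces covalent iminium activation by aprotic Lewis-acid activation of the aldehyde with a cationic oxazaborolidinium catalyst, enantiopure 1-(2-methylphenyl)-3,3-diphenyltetrahydro-1H,3H-pyrrolo[1,2-c][1,3,2]oxazaborole protonated by (CF3SO2)2NH (10–20 mol%, CH2Cl2, −78 °C); this catalyst class accepts 2-substituted acroleins and 2-silyloxy dienes. It forms no new compound (F0).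

Step 13 (NHC annulation). α-Substituted enals form homoenolates slowly, cross-benzoin addition to the diketone can compete, and the C4 configuration rests on a protonation. The fallback sets out from 20 and comes back at 21. Wittig mono-methylenation of 20 (Ph3P=CH2, THF, −78 → 0 °C) gives 3-methylbut-3-en-2-one F1. Enamine-catalysed Michael addition of propanal ((R)-2-[diphenyl(trimethylsilyloxy)methyl]pyrrolidine, 10 mol%) sets C4 and gives (2S)-2,4-dimethyl-5-oxohexanal F2. Pinnick oxidation (NaClO2, NaH2PO4, 2-methylbut-2-ene) gives (2S)-2,4-dimethyl-5-oxohexanoic acid F3. Oxidative α-oxylactonisation at the tertiary α-carbon with a chiral aryl iodide catalyst (2,2'-[(2-iodo-1,3-phenylene)bis(oxy)]bis(N-mesitylpropanamide), 10 mol%, mCPBA, trivalent iodine as the active species) forms the C6–O bond and gives 21.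

**Further compounds**
F0 | step 5 | none | none
F1 | step 13 | 3-methylbut-3-en-2-one | CC(=C)C(C)=O
F2 | step 13 | (2S)-2,4-dimethyl-5-oxohexanal (C4 epimers) | C[C@H](C=O)CC(C)C(C)=O
F3 | step 13 | (2S)-2,4-dimethyl-5-oxohexanoic acid (C4 epimers) | C[C@H](C(=O)O)CC(C)C(C)=O
F4 | step 15 | tris-O-trimethylsilyl (C9, C11, C13) silyl enol ether (C7=C8) of 22 | C[C@H]1C[C@](C)(OC1=O)C(O[Si](C)(C)C)=C[C@@H](O[Si](C)(C)C)[C@H]2[C@H](O[Si](C)(C)C)[C@@]3(C)OC4=CC(=O)O[C@@]24C[C@@]3(C)O[Si](C)(C)C
F5 | step 15 | tris-O-trimethylsilyl (C9, C11, C13) ether of Michael adduct 23 | C[C@H]1C[C@](C)(OC1=O)C(=O)[C@@H]2[C@@H](O[Si](C)(C)C)[C@H]3[C@H](O[Si](C)(C)C)[C@@]4(C)O[C@@]25CC(=O)O[C@@]35C[C@@]4(C)O[Si](C)(C)C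
F6 | step 15 | tris-O-trimethylsilyl (C9, C11, C13) ether of target 24 | C[C@H]1C[C@](C)(O)C(=O)[C@@H]2[C@@H](O[Si](C)(C)C)[C@H]3[C@H](O[Si](C)(C)C)[C@@]4(C)O[C@@]25/C(=C\1O)C(=O)O[C@@]35C[C@@]4(C)O[Si](C)(C)C
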